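The enabling feature is that the ester carbonyl C1 and the α-methylene C2 form an acetate unit capping an unbranched, unfunctionalised C26 acyl chain (C3–C28). The phenyl ring of the O-benzyl group is the only ring and stays a spectator.
Retrosynthesis: C3 is first taken back up the oxidation ladder (CH2 ← C2=C3 enoate ← C3 carbinol ← C3 ketone). The C2–C3 bond is then cut into a hexacosanoyl electrophile and a benzyl malonate nucleophile that gives up its free carboxyl as CO2, and the benzyl O–C1 bond is traced back to benzyl alcohol and Meldrum's acid.
Forward: the half ester and the C26 acyl imidazolide are made in parallel, one step each, and joined at C2–C3, so the full C28 chain and the benzyl ester are in place together. The C3 oxygen is then removed by reduction, dehydration and conjugate reduction, the order a fatty acid synthase follows.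
No ring is formed at any stage and the target has no stereocentre. The C3 carbinol is made racemic and erased by the elimination, and the alkene geometry disappears in the last step.

Key step: step 3

Remark: hexacosanoic (cerotic) acid is taken as a purchasable fatty acid. All C26–C28 compounds are waxes, so solvents and temperatures are chosen for solubility, and purification is expected to rest mainly on crystallisation.

Step 1
Reactants: 1 Meldrum's acid (2,2-dimethyl-1,3-dioxane-4,6-dione); 2 benzyl alcohol
Product: 3 monobenzyl malonate (3-(benzyloxy)-3-oxopropanoic acid)
Conditions: toluene, 105 °C, 20 h; extraction into aq Na2CO3, then 1 M HCl, EtOAc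
Reagents that add atoms: none
Why: Alcoholysis of Meldrum's acid: benzyl alcohol should open the doubly activated cyclic acylal at one of its two equivalent carbonyls with expulsion of acetone, which leaves exactly one benzyl ester and one free carboxyl, and the acid is freed from neutral material by the base extraction.

Step 2
Reactants: 4 hexacosanoic acid; 5 1,1'-carbonyldiimidazole
Product: 6 1-hexacosanoylimidazole
Conditions: 5 (1.05 equiv), dry THF, 50 °C, 2 h, N2; evaporation, solid used as such
Reagents that add atoms: 1,1'-carbonyldiimidazole (5), O=C(n1ccnc1)n1ccnc1
Why: Acyl imidazolide formation with carbonyldiimidazole: escape of CO2 makes the activation irreversible under neutral conditions, the saturated chain offers no other reactive site, and the warming serves only to keep the waxy acid in solution.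

Step 3
Reactants: 3 monobenzyl malonate; 6 1-hexacosanoylimidazole
Product: 10 benzyl 3-oxooctacosanoate, via magnesium benzyl malonate chelate 7 (not isolated), via chloromagnesium acylmalonate 8 (not isolated), via chloromagnesium enolate 9 (not isolated)
Conditions: 3 (1.6 equiv), anhydrous MgCl2 (1.6 equiv), Et3N (3.3 equiv), THF, 25 °C, 2 h; then 6 in warm THF, 45 °C, 16 h; 1 M HCl
Reagents that add atoms: magnesium chloride, [Mg+2].[Cl-].[Cl-] (its atoms sit only in 7, 8 and 9; none stays in 10)
Why: MgCl2 and Et3N should turn 3 into the chelated enolate carboxylate 7, because coordination of both carbonyl oxygens to divalent magnesium makes the C2 hydrogens acidic enough for an amine base. C2 of 7 then adds to the acyl carbon of 6 and the tetrahedral adduct expels imidazole, which forms the C2–C3 bond and gives acylmalonate 8; 8 sheds CO2 from its carboxylate to leave the chelated enolate 9, and 9 is protonated to 10 only in the acid quench. The closest known reaction type is the decarboxylative Claisen (Masamune–Claisen) condensation of a magnesium malonate half ester with an acyl imidazolide, the flask counterpart of the ketosynthase step of fatty acid biosynthesis. No ring closes and no lasting stereocentre arises, since the labile C2 centre of 8 is flattened when CO2 leaves. The step needs C- over O-acylation and one acylation only: the first is secured by magnesium, which ties up both oxygens of 7 and leaves carbon as the free nucleophilic site, the second by storage of the product as the unreactive enolate 9 until work-up. The acyl donor carries nothing but a saturated chain and its own α-hydrogens are out of reach of Et3N, so self-condensation is not expected.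

Step 4
Reactants: 10 benzyl 3-oxooctacosanoate
Product: 11 benzyl 3-hydroxyoctacosanoate (racemic)
Conditions: NaBH4 (0.5 equiv), THF–i-PrOH 5:1, 0 → 20 °C; 0.5 M HCl
Reagents that add atoms: none
Why: Chemoselective borohydride reduction of a ketone beside an ester: the C3 ketone is far more electrophilic than the benzyl ester, the limited hydride charge and the hindered alcohol cosolvent should hold back 1,3-diol formation and ester exchange, and the new C3 stereocentre is formed racemic by design, since no control element is present and step 5 removes it.

Step 5
Reactants: 11 benzyl 3-hydroxyoctacosanoate (racemic)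
Product: 13 benzyl (E)-octacos-2-enoate, via benzyl 3-(mesyloxy)octacosanoate 12 (not isolated)
Conditions: MsCl (1.3 equiv), Et3N (1.5 equiv), CH2Cl2, 0 → 20 °C; then DBU (2 equiv), 20 °C
Reagents that add atoms: methanesulfonyl chloride, CS(=O)(=O)Cl (its CH3SO2 group sits only in 12; none stays in 13)
Why: Mesylation followed by base-induced E1cB-type β-elimination: the C2 hydrogens are acidified by the ester and the C3 mesylate is a good leaving group, so DBU should give the conjugated enoate, mainly as the (E) isomer, whose geometry is of no consequence for step 6.

Step 6
Reactants: 13 benzyl (E)-octacos-2-enoate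
Product: 14 benzyl octacosanoate (target)
Conditions: [(Ph3P)CuH]6 (1 mol %), 1,2-bis(diphenylphosphino)benzene (6 mol %), Me(EtO)2SiH (2 equiv), t-BuOH (2 equiv), degassed toluene, 30 °C; aq NH4Cl
Reagents that add atoms: none
Why: Copper hydride catalysed conjugate (1,4) reduction of an enoate: the soft Cu–H delivers hydride to C3, t-BuOH supplies the proton at C2 and the silane regenerates Cu–H, while the ester carbonyl and the benzylic C–O bond, which hydrogenation over palladium would cleave, should stay intact.

Compound list
1 | Meldrum's acid (2,2-dimethyl-1,3-dioxane-4,6-dione) | CC1(C)OC(=O)CC(=O)O1 | starting material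
2 | benzyl alcohol | OCc1ccccc1 | starting material
3 | monobenzyl malonate (3-(benzyloxy)-3-oxopropanoic acid) | OC(=O)CC(=O)OCc1ccccc1 | intermediate
4 | hexacosanoic acid | CCCCCCCCCCCCCCCCCCCCCCCCCC(=O)O | starting material
5 | 1,1'-carbonyldiimidazole | O=C(n1ccnc1)n1ccnc1 | starting material
6 | 1-hexacosanoylimidazole | CCCCCCCCCCCCCCCCCCCCCCCCCC(=O)n1ccnc1 | intermediate
7 | magnesium chelate of monobenzyl malonate (enolate carboxylate; formed in the flask in step 3) | [Mg+2].[O-]C(=O)/C=C(\[O-])OCc1ccccc1 | intermediate
8 | chloromagnesium 2-(benzyloxycarbonyl)-3-oxooctacosanoate (racemic, labile at C2; formed in the flask in step 3) | CCCCCCCCCCCCCCCCCCCCCCCCCC(=O)C(C(=O)[O-])C(=O)OCc1ccccc1.[Mg+2].[Cl-] | intermediate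
9 | chloromagnesium (Z)-enolate of benzyl 3-oxooctacosanoate (formed in the flask in step 3) | CCCCCCCCCCCCCCCCCCCCCCCCC/C([O-])=C/C(=O)OCc1ccccc1.[Mg+2].[Cl-] | intermediate
10 | benzyl 3-oxooctacosanoate | CCCCCCCCCCCCCCCCCCCCCCCCCC(=O)CC(=O)OCc1ccccc1 | intermediate
11 | benzyl 3-hydroxyoctacosanoate (racemic) | CCCCCCCCCCCCCCCCCCCCCCCCCC(O)CC(=O)OCc1ccccc1 | intermediate
12 | benzyl 3-(mesyloxy)octacosanoate (racemic; formed in the flask in step 5) | CCCCCCCCCCCCCCCCCCCCCCCCCC(OS(C)(=O)=O)CC(=O)OCc1ccccc1 | intermediate
13 | benzyl (E)-octacos-2-enoate | CCCCCCCCCCCCCCCCCCCCCCCCC/C=C/C(=O)OCc1ccccc1 | intermediate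
14 | benzyl octacosanoate | CCCCCCCCCCCCCCCCCCCCCCCCCCCC(=O)OCc1ccccc1 | target

Total step count: 6.
Longest linear sequence: 5 steps (4 → 6 → 10 → 11 → 13 → 14). The branch 1 → 3 → 10 onward is of equal length.

Steps most likely to fail

Risk 1, step 3. The acylation may stall because the waxy acyl donor and the magnesium slurry mix poorly. Hydrolysis of the imidazolide on work-up and protodecarboxylation of the malonate would then outrun C–C bond formation. The fallback sets out from 4 and comes back at 10. It forms the same C2–C3 bond with a different malonate equivalent, the much more acidic cyclic one, under homogeneous conditions. Acid 4 is coupled with Meldrum's acid 1 (DCC, DMAP, CH2Cl2–THF, 0 → 25 °C) to give 5-(1-hydroxyhexacosylidene)-2,2-dimethyl-1,3-dioxane-4,6-dione F1. This acyl Meldrum's acid is then heated with benzyl alcohol 2 in toluene at reflux, where loss of acetone and CO2 and capture by the alcohol should deliver 10.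

Risk 2, step 6. Hydride transfer to a weakly electrophilic β-alkyl enoate may be slow, and the catalyst may die from traces of air. Incomplete conversion would leave two waxes of nearly equal polarity that resist separation. The fallback sets out from 13 and comes back at 14, and it gives up chemoselectivity instead of relying on it. Exhaustive hydrogenation (H2, palladium on carbon, THF–EtOAc, 40 °C) saturates C2=C3 and cleaves the benzyl ester at once to give octacosanoic acid F2, which is purified by crystallisation. It is then re-esterified with benzyl alcohol 2 (cat. p-TsOH, toluene, Dean–Stark reflux; Fischer esterification) to 14.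

Risk 3, step 5. The elimination may stay incomplete, or prolonged contact with base may move the double bond out of conjugation, to a position that the conjugate reduction cannot touch. The fallback sets out from 11 and comes back at 14, so it bypasses the alkene and step 6 altogether by a Barton–McCombie deoxygenation. Alcohol 11 is acylated with O-phenyl chlorothionoformate (pyridine, cat. DMAP, CH2Cl2, 20 °C) to give benzyl 3-(phenoxycarbonothioyloxy)octacosanoate F3. This thionocarbonate is reduced with Bu3SnH and AIBN in toluene at 90 °C. The secondary C3 radical has no fragmentation path open to it, and the benzyl ester is inert to the stannane.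

Further compounds
F1 | step 3 | 5-(1-hydroxyhexacosylidene)-2,2-dimethyl-1,3-dioxane-4,6-dione | CCCCCCCCCCCCCCCCCCCCCCCCCC(O)=C1C(=O)OC(C)(C)OC1=O
F2 | step 6 | octacosanoic acid | CCCCCCCCCCCCCCCCCCCCCCCCCCCC(=O)O
F3 | step 5 | benzyl 3-(phenoxycarbonothioyloxy)octacosanoate (racemic) | CCCCCCCCCCCCCCCCCCCCCCCCCC(OC(=S)Oc1ccccc1)CC(=O)OCc1ccccc1
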